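**Strategy.** The ten-membered carbocycle (ring A; germacrane numbering: C1=C10 alkene, C4–C5 oxirane, C6 ester, C7 isopropyl, C8 carbinol) is closed last at the C9–C10 bond. The key step exploits the homoallylic alcohol array C8(OH)–C9H2–C10(Me)=C1 of ring A: a nickel-catalysed reductive cross-electrophile coupling joins the (E)-alkenyl iodide carbon C10 to the primary bromide carbon C9 of an acyclic, protecting-group-free bromohydrin ester and gives the target directly. The precursor comes from an Evans syn aldol (C6, C7), an allylic-strain-controlled epoxidation (C4, C5) and an Evans–Tishchenko reaction that installs the trimethoxybenzoate and the anti C8 carbinol in one operation.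

Key step: step 12

Remark on the chemistry: the target is read from its SMILES as the (1(10)E,4R,5R,6S,7R,8R) isomer, germacrane atom numbers are used in the Why lines, and compounds 1, 3, 11, 12 and 21 are taken as commercial.

Step 1
Reactants: 1 pent-3-yn-1-ol
Product: 2 5-bromopent-2-yne
Conditions: CBr4, PPh3, CH2Cl2, 0 °C to rt
Reagents that add atoms: carbon tetrabromide, BrC(Br)(Br)Br
Why: Appel bromination converts the primary alcohol into the bromide under neutral conditions that leave the internal alkyne untouched.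

Step 2
Reactants: 2 5-bromopent-2-yne; 3 ethyl but-2-ynoate
Product: 6 ethyl (2E)-3-methyloct-2-en-6-ynoate, via pent-3-ynylmagnesium bromide 4 (not isolated), via alkenylcopper adduct 5 (not isolated)
Conditions: Mg, THF; CuI, THF, −40 °C; then 3, −78 °C; aq NH4Cl at −78 °C
Reagents that add atoms: none
Why: The Grignard-derived alkylcopper adds syn across the ynoate (carbocupration, conjugate addition) and cold protonation of the alkenylcopper with retention fixes the (2E) trisubstituted alkene that becomes C4=C5.

Step 3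
Reactants: 6 ethyl (2E)-3-methyloct-2-en-6-ynoate
Product: 7 (2E)-3-methyloct-2-en-6-yn-1-ol
Conditions: i-Bu2AlH, CH2Cl2, −78 °C; aq potassium sodium tartrate (KNaC4H4O6)
Reagents that add atoms: none
Why: 1,2-Reduction of the enoate with i-Bu2AlH gives the allylic alcohol without touching the alkyne or the alkene geometry.

Step 4
Reactants: 7 (2E)-3-methyloct-2-en-6-yn-1-ol
Product: 9 (2E,6E)-7-iodo-3-methylocta-2,6-dien-1-ol, via bis-zirconocene alkenyl alkoxide 8 (not isolated)
Conditions: Cp2Zr(H)Cl (excess), THF, rt to 45 °C; then I2, THF, 0 °C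
Reagents that add atoms: iodine, II
Why: Hydrozirconation is a syn addition, excess Cp2Zr(H)Cl equilibrates zirconium to the less hindered methyl-bearing alkyne carbon, and iodinolysis with retention should give the (6E)-alkenyl iodide (future C10–I trans to C2) while the trisubstituted alkene is too hindered to react.

Step 5
Reactants: 9 (2E,6E)-7-iodo-3-methylocta-2,6-dien-1-ol
Product: 10 (2E,6E)-7-iodo-3-methylocta-2,6-dienal
Conditions: MnO2, CH2Cl2, rt
Reagents that add atoms: none
Why: MnO2 oxidises only the allylic alcohol to the enal and leaves the alkenyl iodide and both alkene geometries intact.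

Step 6
Reactants: 11 (4S)-4-benzyl-1,3-oxazolidin-2-one; 12 3-methylbutanoyl chloride
Product: 14 (4S)-4-benzyl-3-(3-methylbutanoyl)-1,3-oxazolidin-2-one, via lithium oxazolidinide 13 (not isolated)
Conditions: n-BuLi, THF, −78 °C; then 12, −78 to 0 °C
Reagents that add atoms: none
Why: N-Acylation of the lithiated oxazolidinone with the acid chloride is the standard entry to the Evans imide.

Step 7
Reactants: 14 (4S)-4-benzyl-3-(3-methylbutanoyl)-1,3-oxazolidin-2-one; 10 (2E,6E)-7-iodo-3-methylocta-2,6-dienal
Product: 16 (4S)-4-benzyl-3-[(2S,3R,4E,8E)-3-hydroxy-9-iodo-5-methyl-2-(propan-2-yl)deca-4,8-dienoyl]-1,3-oxazolidin-2-one, via dibutylboron (Z)-enolate 15 (not isolated)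
Conditions: Bu2BOTf, i-Pr2NEt, CH2Cl2, −78 to 0 °C; then 10, −78 to 0 °C; pH 7 buffer, MeOH, H2O2, 0 °C
Reagents that add atoms: none
Why: Evans syn aldol, in which the (Z)-boron enolate reacts through a Zimmerman–Traxler chair on the face opposite the benzyl group, which should set C7 (isopropyl) and C6 (carbinol) syn with the absolute configuration of the target.

Step 8
Reactants: 16 the syn aldol imide
Product: 17 (2S,3R,4E,8E)-3-hydroxy-9-iodo-N-methoxy-N,5-dimethyl-2-(propan-2-yl)deca-4,8-dienamide
Conditions: MeNHOMe·HCl, AlMe3, CH2Cl2, −20 to 0 °C; aq potassium sodium tartrate (KNaC4H4O6)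
Reagents that add atoms: N,O-dimethylhydroxylamine hydrochloride, CNOC.Cl
Why: Aluminium amide transamination (Weinreb amide formation) of the β-hydroxy imide is assisted by the free hydroxyl and is placed before the epoxidation so that no Lewis acid meets the oxirane.

Step 9
Reactants: 17 the hydroxy Weinreb amide
Product: 18 (2S,3S)-3-hydroxy-3-[(2R,3R)-3-[(3E)-4-iodopent-3-en-1-yl]-3-methyloxiran-2-yl]-N-methoxy-N-methyl-2-(propan-2-yl)propanamide
Conditions: mCPBA, NaHCO3, CH2Cl2, 0 °C
Reagents that add atoms: 3-chloroperoxybenzoic acid, O=C(OO)c1cccc(Cl)c1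
Why: Hydroxyl-directed Prilezhaev epoxidation in which A1,3 strain between the C4 methyl and C6 holds the carbinol C–H in the alkene plane, so the peracid attacks syn to OH and anti to the C7 branch and should give the threo (4R,5R) trans-epoxide, while the iodine-deactivated C1=C10 alkene is left alone.

Step 10
Reactants: 18 the epoxy Weinreb amide
Product: 20 (3S,4S)-1-bromo-4-hydroxy-4-[(2R,3R)-3-[(3E)-4-iodopent-3-en-1-yl]-3-methyloxiran-2-yl]-3-(propan-2-yl)butan-2-one, via dilithium tetrahedral adduct 19 (not isolated)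
Conditions: MeLi·LiBr (1 equiv), THF, −78 °C; then BrCH2I and MeLi·LiBr added dropwise, −78 °C; AcOH, THF, −78 °C
Reagents that add atoms: bromoiodomethane, BrCI
Why: Bromomethyllithium formed by fast iodine–lithium exchange adds once to the Weinreb amide (stable chelated tetrahedral adduct) and the cold acidic quench releases the bromomethyl ketone, which brings in C9 as an electrophilic CH2Br.

Step 11
Reactants: 20 the hydroxy bromomethyl ketone; 21 3,4,5-trimethoxybenzaldehyde
Product: 23 (1S,2R,3S)-4-bromo-3-hydroxy-1-[(2R,3R)-3-[(3E)-4-iodopent-3-en-1-yl]-3-methyloxiran-2-yl]-2-(propan-2-yl)butyl 3,4,5-trimethoxybenzoate, via hemiacetal 22 (not isolated)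
Conditions: SmI2 (30 mol %, premixed with excess 21), THF, −10 °C
Reagents that add atoms: none
Why: Evans–Tishchenko reaction in which the C6 hydroxyl forms a hemiacetal with the aldehyde and, in a samarium-bridged chair, its hydride is delivered intramolecularly to the C8 ketone, which should set the C8 carbinol 1,3-anti to C6–O and leave the 3,4,5-trimethoxybenzoate on O6 in the same operation.

Step 12
Reactants: 23 the bromohydrin ester
Product: 24 CNP0279501.1, (1R,4E,7R,8R,9S,10R)-7-hydroxy-1,5-dimethyl-8-(propan-2-yl)-11-oxabicyclo[8.1.0]undec-4-en-9-yl 3,4,5-trimethoxybenzoate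
Conditions: NiBr2·glyme (30 mol %), 4,4′-di-tert-butyl-2,2′-bipyridine, NaI (50 mol %), Mn powder, DMA, 40 °C, syringe-pump addition of 23 over 12 h (final 2 mM)
Reagents that add atoms: none
Why: Proposed new method: zerovalent nickel (from NiBr2·glyme, the bipyridine and Mn) inserts into the C10–I bond with retention of the (E) geometry, a monovalent nickel species abstracts bromine from C9, and the primary C9 radical is captured by the alkenylnickel of the same molecule to give a trivalent nickel metallacycle that reductively eliminates the C9–C10 bond. The closest known reaction type is the intermolecular nickel/bipyridine reductive cross-electrophile coupling of alkenyl halides with primary alkyl bromides, including its halohydrin and epoxide variants that give homoallylic alcohols, run here intramolecularly. Ring A is closed as a 10-membered carbocycle by C(sp3)–C(sp2) reductive elimination from an 11-membered nickelacycle, with the endocyclic alkene already in place. No stereocentre is created, the five existing centres are spectators and the alkene geometry is carried over from the iodide. The step needs cross-coupling over homo-coupling, which the different activation modes of the alkenyl iodide (two-electron oxidative addition) and the alkyl bromide (halogen-atom abstraction) should secure, and cyclisation over oligomerisation, which slow addition into an excess of catalyst and the conformational bias of the (E)-alkene and trans-epoxide in the chain should favour. The trisubstituted oxirane, the aryl ester and the free C8 hydroxyl should survive because no acid, base or strong Lewis acid is present.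

**Compound list**

1 | pent-3-yn-1-ol | CC#CCCO | starting material
2 | 5-bromopent-2-yne | CC#CCCBr | intermediate
3 | ethyl but-2-ynoate | CC#CC(=O)OCC | starting material
4 | pent-3-ynylmagnesium bromide (not isolated) | CC#CCC[Mg]Br | intermediate
5 | ethyl (2Z)-2-cuprio-3-methyloct-2-en-6-ynoate, alkenylcopper adduct with copper cis to the new chain (not isolated) | CCOC(=O)/C([Cu])=C(\C)CCC#CC | intermediate
6 | ethyl (2E)-3-methyloct-2-en-6-ynoate | CCOC(=O)/C=C(\C)CCC#CC | intermediate
7 | (2E)-3-methyloct-2-en-6-yn-1-ol | OC/C=C(\C)CCC#CC | intermediate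
8 | Cp2Zr(Cl) alkoxide of (2E,6E)-7-[Cp2Zr(Cl)]-3-methylocta-2,6-dien-1-ol (not isolated) | Cl[Zr](OC/C=C(\C)CC/C=C(\C)[Zr](Cl)(C1C=CC=C1)C1C=CC=C1)(C1C=CC=C1)C1C=CC=C1 | intermediate
9 | (2E,6E)-7-iodo-3-methylocta-2,6-dien-1-ol | OC/C=C(\C)CC/C=C(\C)I | intermediate
10 | (2E,6E)-7-iodo-3-methylocta-2,6-dienal | O=C/C=C(\C)CC/C=C(\C)I | intermediate
11 | (4S)-4-benzyl-1,3-oxazolidin-2-one | O=C1N[C@@H](Cc2ccccc2)CO1 | starting material
12 | 3-methylbutanoyl chloride | CC(C)CC(Cl)=O | starting material
13 | lithium salt of (4S)-4-benzyl-1,3-oxazolidin-2-one (not isolated) | [Li]N1C(=O)OC[C@@H]1Cc1ccccc1 | intermediate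
14 | (4S)-4-benzyl-3-(3-methylbutanoyl)-1,3-oxazolidin-2-one | CC(C)CC(=O)N1C(=O)OC[C@@H]1Cc1ccccc1 | intermediate
15 | dibutylboron (Z)-enolate of 14 (not isolated) | CCCCB(CCCC)O/C(=C\C(C)C)N1C(=O)OC[C@@H]1Cc1ccccc1 | intermediate
16 | (4S)-4-benzyl-3-[(2S,3R,4E,8E)-3-hydroxy-9-iodo-5-methyl-2-(propan-2-yl)deca-4,8-dienoyl]-1,3-oxazolidin-2-one | O=C(N1C(=O)OC[C@@H]1Cc1ccccc1)[C@@H](C(C)C)[C@H](O)/C=C(\C)CC/C=C(\C)I | intermediate
17 | (2S,3R,4E,8E)-3-hydroxy-9-iodo-N-methoxy-N,5-dimethyl-2-(propan-2-yl)deca-4,8-dienamide | CON(C)C(=O)[C@@H](C(C)C)[C@H](O)/C=C(\C)CC/C=C(\C)I | intermediate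
18 | (2S,3S)-3-hydroxy-3-[(2R,3R)-3-[(3E)-4-iodopent-3-en-1-yl]-3-methyloxiran-2-yl]-N-methoxy-N-methyl-2-(propan-2-yl)propanamide | CON(C)C(=O)[C@@H](C(C)C)[C@H](O)[C@H]1O[C@]1(C)CC/C=C(\C)I | intermediate
19 | dilithium tetrahedral adduct of 18 with bromomethyllithium, hemiaminal centre undefined (not isolated) | [Li]OC(CBr)(N(C)OC)[C@@H](C(C)C)[C@H](O[Li])[C@H]1O[C@]1(C)CC/C=C(\C)I | intermediate
20 | (3S,4S)-1-bromo-4-hydroxy-4-[(2R,3R)-3-[(3E)-4-iodopent-3-en-1-yl]-3-methyloxiran-2-yl]-3-(propan-2-yl)butan-2-one | BrCC(=O)[C@@H](C(C)C)[C@H](O)[C@H]1O[C@]1(C)CC/C=C(\C)I | intermediate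
21 | 3,4,5-trimethoxybenzaldehyde | COc1cc(C=O)cc(OC)c1OC | starting material
22 | hemiacetal of the C6 hydroxyl of 20 with 21, hemiacetal centre undefined (not isolated) | COc1cc(C(O)O[C@@H]([C@H](C(C)C)C(=O)CBr)[C@@H]2[C@](CC/C=C(\C)I)(C)O2)cc(OC)c1OC | intermediate
23 | (1S,2R,3S)-4-bromo-3-hydroxy-1-[(2R,3R)-3-[(3E)-4-iodopent-3-en-1-yl]-3-methyloxiran-2-yl]-2-(propan-2-yl)butyl 3,4,5-trimethoxybenzoate | COc1cc(C(=O)O[C@@H]([C@H](C(C)C)[C@H](O)CBr)[C@@H]2[C@](CC/C=C(\C)I)(C)O2)cc(OC)c1OC | intermediate
24 | CNP0279501.1, (1R,4E,7R,8R,9S,10R)-7-hydroxy-1,5-dimethyl-8-(propan-2-yl)-11-oxabicyclo[8.1.0]undec-4-en-9-yl 3,4,5-trimethoxybenzoate | COc1cc(C(=O)O[C@H]2[C@H](C(C)C)[C@H](O)C/C(C)=C/CC[C@@]3(C)O[C@H]23)cc(OC)c1OC | target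

**Step count.** Total: 12 steps. Longest linear sequence: 11 steps (steps 1–5 and 7–12); step 6 is a one-step side branch.

**Steps most likely to fail**

1. Step 12 (Proposed new method). What may go wrong: the C9 radical is captured by the alkenylnickel of another molecule (oligomerisation) or is reduced before capture (hydrodehalogenation), so the medium ring does not close. Fallback with known chemistry, setting out from 18 and coming back at 24: the ring is closed at the same bond by a palladium-catalysed intramolecular α-alkenylation of a ketone enolate, and the Evans–Tishchenko reaction is moved to the end.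
 - O6 of 18 is silylated (TESCl, imidazole, DMF) to give the triethylsilyl ether Weinreb amide F1.
 - MeMgBr (THF, 0 °C) gives the methyl ketone F2, in which C9 is a CH3 group.
 - The kinetic lithium enolate of F2 (LiHMDS, THF, −78 °C) is coupled with the C10 iodide by zerovalent palladium (Pd2(dba)3, P(t-Bu)3, high dilution, rt to 50 °C) to give the macrocyclic β,γ-unsaturated ketone F3.
 - HF·pyridine (pyridine, THF, 0 °C) frees the hydroxyl to give the macrocyclic β-hydroxy ketone F4.
 - The Evans–Tishchenko reaction of F4 with 21 (SmI2 cat., THF, −10 °C) then sets the anti C8 carbinol, places the ester on O6 and gives 24.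

2. Step 11. What may go wrong: single-electron reduction of the C–Br bond by residual divalent samarium, intramolecular O-alkylation of the hydroxy bromoketone to a furanone before hemiacetal formation, or acyl migration from O6 to O8 after the hydride transfer. Fallback, setting out from 18 and coming back at 23: the ester is installed first and C8 is set by substrate-controlled reduction.
 - 18 is acylated on O6 (3,4,5-trimethoxybenzoyl chloride, DMAP, Et3N, CH2Cl2) to give the ester Weinreb amide F5.
 - Bromomethyllithium is added as in step 10 to give the bromomethyl ketone ester F6; the chelating Weinreb amide should react before the hindered aryl ester.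
 - LiBH(s-Bu)3 (THF, −78 °C, AcOH quench) reduces the C8 ketone under Felkin–Anh control, with hydride entering anti to the C6 branch, which should give the same C8 configuration and hence 23.

3. Step 10. What may go wrong: decomposition of the carbenoid before it adds, halogen–lithium exchange at the alkenyl iodide, or attack of the C6 alkoxide on the neighbouring oxirane. Fallback, setting out from 18 and coming back at 20: C9 is introduced as a methyl group and brominated afterwards.
 - MeMgBr (3 equiv, THF, 0 °C) converts 18 into the β-hydroxy methyl ketone F7.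
 - LDA (2.2 equiv) with TMSCl (THF, −78 °C) gives the kinetic, less substituted silyl enol ether with the hydroxyl also silylated, the bis-trimethylsilyl compound F8.
 - NBS (THF, −78 °C) brominates the enol ether at C9, and aqueous citric acid frees the hydroxyl to give 20.

**Further compounds**

F1 | step 12 | (2S,3S)-3-[(2R,3R)-3-[(3E)-4-iodopent-3-en-1-yl]-3-methyloxiran-2-yl]-N-methoxy-N-methyl-2-(propan-2-yl)-3-(triethylsilyloxy)propanamide | CON(C)C(=O)[C@@H](C(C)C)[C@H](O[Si](CC)(CC)CC)[C@H]1O[C@]1(C)CC/C=C(\C)I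
F2 | step 12 | (3S,4S)-4-[(2R,3R)-3-[(3E)-4-iodopent-3-en-1-yl]-3-methyloxiran-2-yl]-3-(propan-2-yl)-4-(triethylsilyloxy)butan-2-one | CC(=O)[C@@H](C(C)C)[C@H](O[Si](CC)(CC)CC)[C@H]1O[C@]1(C)CC/C=C(\C)I
F3 | step 12 | (1R,4E,8S,9S,10R)-1,5-dimethyl-8-(propan-2-yl)-9-(triethylsilyloxy)-11-oxabicyclo[8.1.0]undec-4-en-7-one | CC[Si](CC)(CC)O[C@H]2[C@H](C(C)C)C(=O)C/C(C)=C/CC[C@@]3(C)O[C@H]23
F4 | step 12 | (1R,4E,8S,9S,10R)-9-hydroxy-1,5-dimethyl-8-(propan-2-yl)-11-oxabicyclo[8.1.0]undec-4-en-7-one | O[C@H]2[C@H](C(C)C)C(=O)C/C(C)=C/CC[C@@]3(C)O[C@H]23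
F5 | step 11 | (1S,2S)-1-[(2R,3R)-3-[(3E)-4-iodopent-3-en-1-yl]-3-methyloxiran-2-yl]-3-[methoxy(methyl)amino]-3-oxo-2-(propan-2-yl)propyl 3,4,5-trimethoxybenzoate | COc1cc(C(=O)O[C@@H]([C@H](C(C)C)C(=O)N(C)OC)[C@@H]2[C@](CC/C=C(\C)I)(C)O2)cc(OC)c1OC
F6 | step 11 | (1S,2S)-4-bromo-1-[(2R,3R)-3-[(3E)-4-iodopent-3-en-1-yl]-3-methyloxiran-2-yl]-3-oxo-2-(propan-2-yl)butyl 3,4,5-trimethoxybenzoate | COc1cc(C(=O)O[C@@H]([C@H](C(C)C)C(=O)CBr)[C@@H]2[C@](CC/C=C(\C)I)(C)O2)cc(OC)c1OC
F7 | step 10 | (3S,4S)-4-hydroxy-4-[(2R,3R)-3-[(3E)-4-iodopent-3-en-1-yl]-3-methyloxiran-2-yl]-3-(propan-2-yl)butan-2-one | CC(=O)[C@@H](C(C)C)[C@H](O)[C@H]1O[C@]1(C)CC/C=C(\C)I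
F8 | step 10 | trimethyl{[(3S,4S)-4-[(2R,3R)-3-[(3E)-4-iodopent-3-en-1-yl]-3-methyloxiran-2-yl]-3-(propan-2-yl)-4-(trimethylsilyloxy)but-1-en-2-yl]oxy}silane | C=C(O[Si](C)(C)C)[C@@H](C(C)C)[C@H](O[Si](C)(C)C)[C@H]1O[C@]1(C)CC/C=C(\C)I
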